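**Plan**
Core numbering: C1 and C4 are the bridgeheads, C2 the ketone, C3 the carbinol, C5=C6 the alkene (C5 carries the side chain), C7 the aryl carbon, C8 the ester carbon.
Retrosynthesis: cut the side-chain C=C (Wittig with an ylide on the (S)-aryl-lactate); then, in one operation, the C5=C6 double bond and the C3–C4 bond; then the C2–C3 acyl bond (Claisen), the C4–C5 bond (copper-catalysed opening of an enol lactone) and the lactone (carbene-catalysed annulation of an enal).
Forward: aryl aldehyde → enal → 4-aryl enol lactone → open-chain 2-alkylidene ester → β-keto ester → doubly masked open-chain precursor → cyclohexanone ring (C1–C2–C3–C4–C8–C7), then cyclohexene ring (C1–C6=C5–C4–C8–C7) in one pot → dienoate → decarboxylation → debenzylation.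
Enabling feature: the two rings share the C7–C8 bridge; C3 is α to the C2 ketone (made the most acidic carbon by a temporary allyl ester), C4 is β to the C8 ester, and C5/C6 are an aldehyde α-carbon and a formyl carbon held 1,4-cis on that cyclohexanone. A Michael addition followed by an aldol condensation therefore builds the bicyclo[2.2.2]octenone from an open chain.
Stereochemistry: C7 from the chiral carbene catalyst; C4 and C8 from 1,3-allylic strain in the Michael step and protonation of the ester enolate; C1 fixed by the bicycle; C3 by face-selective ketonisation after loss of the allyl ester; the lactate centre from methyl (S)-glycidate.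
Helpers: allyl ester at C3, two dioxolanes, five benzyl ethers; they are removed in the key step and in the last two steps.

Key step: step 7

Remark: the sodium enolate of methyl 3-oxopropanoate is taken as a catalogue reagent (it is otherwise made from methyl acetate, methyl formate and NaOMe).
Remark: carbons that are epimer mixtures of no consequence (the α-benzyloxy carbon before step 10, the dioxolane- or formyl-bearing carbon before the aldol event) carry no descriptor in the SMILES.

**Step 1**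
Reactants: 1 3,4-bis(benzyloxy)benzaldehyde; 2 (triphenylphosphoranylidene)acetaldehyde
Product: 3 (2E)-3-[3,4-bis(benzyloxy)phenyl]prop-2-enal
Conditions: 2 (1.1 equiv), toluene, 80 °C
Reagents that add atoms: none
Why: Wittig olefination of the aromatic aldehyde with the formyl-stabilised ylide should give the cinnamaldehyde, the stabilised ylide securing the E geometry.

**Step 2**
Reactants: 3 (2E)-3-[3,4-bis(benzyloxy)phenyl]prop-2-enal; 4 sodium (1E)-3-methoxy-3-oxoprop-1-en-1-olate
Product: 5 methyl (4R)-4-[3,4-bis(benzyloxy)phenyl]-2-oxo-3,4-dihydro-2H-pyran-5-carboxylate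
Conditions: 4 (1.5 equiv), 2-mesityl-5a,10b-dihydro-4H,6H-indeno[2,1-b][1,2,4]triazolo[4,3-d][1,4]oxazin-2-ium tetrafluoroborate (10 mol %, the enantiomer that gives 4R), 3,3',5,5'-tetra-tert-butyl-4,4'-diphenoquinone (1.2 equiv), THF, rt; aq. NH4Cl
Reagents that add atoms: none
Why: Carbene-catalysed oxidative [3+3] annulation (oxidation of the enal-derived hydroxy-enamine to an α,β-unsaturated acyl azolium, Michael addition of the 1,3-dicarbonyl enolate at the β-carbon, then O-acylation to the enol lactone) should build the ring, and the chiral catalyst shields one face of the acyl azolium so that the aryl-bearing centre is set as 4R.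

**Step 3**
Reactants: 5 methyl (4R)-4-[3,4-bis(benzyloxy)phenyl]-2-oxo-3,4-dihydro-2H-pyran-5-carboxylate; 6 (1,3-dioxolan-2-ylmethyl)magnesium bromide
Product: 7 (3R,4E)-3-[3,4-bis(benzyloxy)phenyl]-6-(1,3-dioxolan-2-yl)-4-(methoxycarbonyl)hex-4-enoic acid
Conditions: 6 (2.2 equiv), CuBr·SMe2 (10 mol %), THF, −78 to −30 °C; aq. NaH2PO4
Reagents that add atoms: none
Why: Copper-catalysed conjugate addition–elimination of the Grignard reagent at the β-acyloxy acrylate carbon (the ring carboxylate is the leaving group) should open the enol lactone with retention of alkene geometry, so the new carbon stays cis to the aryl-bearing carbon as the ring oxygen was, which gives the (E)-alkylidene ester and leaves the stereocentre untouched.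

**Step 4**
Reactants: 8 (benzyloxy)acetyl chloride; 9 prop-2-en-1-ol
Product: 10 prop-2-en-1-yl (benzyloxy)acetate
Conditions: Et3N (1.2 equiv), DMAP (5 mol %), CH2Cl2, 0 °C to rt
Reagents that add atoms: none
Why: Esterification by acylation of the alcohol with the acid chloride under nucleophilic catalysis should be clean, and no stereocentre is involved.

**Step 5**
Reactants: 7 (3R,4E)-3-[3,4-bis(benzyloxy)phenyl]-6-(1,3-dioxolan-2-yl)-4-(methoxycarbonyl)hex-4-enoic acid; 10 prop-2-en-1-yl (benzyloxy)acetate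
Product: 13 prop-2-en-1-yl (5R,6E)-2-(benzyloxy)-5-[3,4-bis(benzyloxy)phenyl]-8-(1,3-dioxolan-2-yl)-6-(methoxycarbonyl)-3-oxooct-6-enoate (C2 epimers), via acyl imidazolide 11 (not isolated), via lithium enolate 12 (not isolated)
Conditions: 7, 1,1'-carbonyldiimidazole (1.1 equiv), THF, rt; added to 10 (2.5 equiv) pretreated with LiN(SiMe3)2 (2.5 equiv), THF, −78 °C; −78 to −40 °C; aq. NH4Cl
Reagents that add atoms: none
Why: Crossed Claisen condensation in which the N-acylimidazole is a selective acyl donor for the ester enolate and the excess enolate deprotonates the β-keto ester as it forms (which protects it from a second addition) should give the keto ester without touching the aryl-bearing centre, the new α-benzyloxy centre being an epimer mixture of no consequence.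

**Step 6**
Reactants: 13 prop-2-en-1-yl (5R,6E)-2-(benzyloxy)-5-[3,4-bis(benzyloxy)phenyl]-8-(1,3-dioxolan-2-yl)-6-(methoxycarbonyl)-3-oxooct-6-enoate
Product: 15 prop-2-en-1-yl (5R,6E)-2-(benzyloxy)-5-[3,4-bis(benzyloxy)phenyl]-4,8-bis(1,3-dioxolan-2-yl)-6-(methoxycarbonyl)-3-oxooct-6-enoate (C2 and C4 epimers), via enaminone 14 (not isolated)
Conditions: Me2NCH(OMe)2 (3 equiv), toluene, 80 °C; evaporation; then ethane-1,2-diol (5 equiv), anhydrous p-TsOH (1.1 equiv), 4 Å molecular sieves, CH2Cl2, rt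
Reagents that add atoms: N,N-dimethylformamide dimethyl acetal (COC(OC)N(C)C); ethane-1,2-diol (OCCO)
Why: Aminomethylenation with the formamide acetal should occur at the only α-methylene of the ketone (the other α-carbon carries a single hydrogen and cannot give an enaminone), and acid-mediated exchange of the vinylogous amide with the diol (acetalisation) then masks the new formyl carbon as a base-stable dioxolane on an sp3 carbon, formed as an epimer mixture of no consequence.

**Step 7**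
Reactants: 15 prop-2-en-1-yl (5R,6E)-2-(benzyloxy)-5-[3,4-bis(benzyloxy)phenyl]-4,8-bis(1,3-dioxolan-2-yl)-6-(methoxycarbonyl)-3-oxooct-6-enoate
Product: 18 3-(prop-2-en-1-yl) 8-methyl (1S,4S,7S,8R)-3-(benzyloxy)-7-[3,4-bis(benzyloxy)phenyl]-5-formyl-2-oxobicyclo[2.2.2]oct-5-ene-3,8-dicarboxylate (C3 epimers), via Michael adduct 16 (not isolated), via keto dialdehyde 17 (not isolated)
Conditions: Cs2CO3 (20 mol %), MeCN, 40 °C; then, in the same flask, AcOH–H2O (4:1), pyrrolidine (30 mol %), 60 °C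
Reagents that add atoms: water (O)
Why: Catalytic carbonate deprotonates the α-benzyloxy β-keto ester carbon (C3), which adds to the β-carbon (C4) of the 2-alkylidene ester in a 6-(enolendo)-endo-trig Michael closure to the cyclohexanone 16; aqueous acetic acid then frees both aldehydes and pyrrolidinium acetate condenses the α-carbon of the new aldehyde (C5) with the formyl carbon (C6) across the ring, a 6-(enolexo)-exo-trig aldol addition on the boat cyclohexanone followed by dehydration, which closes the cyclohexene ring and completes the bicyclo[2.2.2]octenone. The closest known reaction types are the base-catalysed intramolecular Michael addition of β-keto esters to acrylates and the amine-catalysed Michael/aldol-condensation cascades that give cyclohexene carbaldehydes. C4 is set by the aryl-bearing centre: the (E)-alkylidene forces the CH2 substituent of C4 to be axial in the chair-like transition state, so the aryl group takes the equatorial site and the hydrogen the site facing that CH2 (1,3-allylic strain), which puts the new C3–C4 bond and the aryl group on opposite faces. C8 follows by protonation of the ester enolate anti to the axial side chain (ester equatorial, trans to aryl), the bridgehead C1 is fixed by the bicycle because the formyl-bearing carbon is enolisable and only its cis-1,4 arrangement can close, and the quaternary C3 is left uncontrolled because step 10 resets it. The step needs the Michael addition to come before the aldol event, since the reverse order would pass through a cyclohexadiene whose transannular closure is not under this control; the dioxolanes secure it because neither aldehyde exists until acid is added. It also needs condensation at the aldehyde α-carbon and not at the doubly activated C1, which is secured because only the former aldol can dehydrate to the conjugated enal while the latter is reversible.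

**Step 8**
Reactants: 19 1,2-bis(benzyloxy)-4-bromobenzene; 20 methyl (2S)-oxirane-2-carboxylate
Product: 22 methyl (2S)-3-[3,4-bis(benzyloxy)phenyl]-2-hydroxypropanoate, via aryl Grignard reagent 21 (not isolated)
Conditions: Mg, THF, reflux; then CuI (10 mol %), 20, THF, −40 to −20 °C; aq. NH4Cl
Reagents that add atoms: none
Why: Copper-catalysed SN2 opening of the epoxide by the aryl Grignard reagent at the unsubstituted carbon leaves the C2 stereocentre untouched, so the (S) configuration of the glycidate should be carried into the (S)-aryl-lactate.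

**Step 9**
Reactants: 18 3-(prop-2-en-1-yl) 8-methyl (1S,4S,7S,8R)-3-(benzyloxy)-7-[3,4-bis(benzyloxy)phenyl]-5-formyl-2-oxobicyclo[2.2.2]oct-5-ene-3,8-dicarboxylate; 22 methyl (2S)-3-[3,4-bis(benzyloxy)phenyl]-2-hydroxypropanoate; 23 (triphenylphosphoranylidene)ketene
Product: 25 3-(prop-2-en-1-yl) 8-methyl (1S,4S,7S,8R)-3-(benzyloxy)-7-[3,4-bis(benzyloxy)phenyl]-5-[(1E)-3-({(2S)-3-[3,4-bis(benzyloxy)phenyl]-1-methoxy-1-oxopropan-2-yl}oxy)-3-oxoprop-1-en-1-yl]-2-oxobicyclo[2.2.2]oct-5-ene-3,8-dicarboxylate (C3 epimers), via ylide ester 24 (not isolated)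
Conditions: 22, 23, toluene, 60 °C; then 18, 90 °C
Reagents that add atoms: none
Why: The alcohol adds to the ketene ylide to give the ester-stabilised ylide, whose Wittig reaction with the aldehyde (not the hindered ketone) should give the (E)-dienoate without added base, so the lactate stereocentre is not put at risk.

**Step 10**
Reactants: 25 3-(prop-2-en-1-yl) 8-methyl (1S,4S,7S,8R)-3-(benzyloxy)-7-[3,4-bis(benzyloxy)phenyl]-5-[(1E)-3-({(2S)-3-[3,4-bis(benzyloxy)phenyl]-1-methoxy-1-oxopropan-2-yl}oxy)-3-oxoprop-1-en-1-yl]-2-oxobicyclo[2.2.2]oct-5-ene-3,8-dicarboxylate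
Product: 27 methyl (1S,3S,4S,7S,8R)-3-(benzyloxy)-7-[3,4-bis(benzyloxy)phenyl]-5-[(1E)-3-({(2S)-3-[3,4-bis(benzyloxy)phenyl]-1-methoxy-1-oxopropan-2-yl}oxy)-3-oxoprop-1-en-1-yl]-2-oxobicyclo[2.2.2]oct-5-ene-8-carboxylate, via beta-keto acid 26 (not isolated)
Conditions: Pd(OAc)2 (5 mol %), PPh3 (20 mol %), HCO2H (2.5 equiv), Et3N (3 equiv), THF, rt
Reagents that add atoms: none
Why: Palladium-catalysed deallylation with formate (allyl transfer to zerovalent palladium, hydride capture of the allyl group) gives the β-keto acid, which loses CO2 to an enol that can only be the C2–C3 enol because C1 is a bridgehead, and ketonisation by protonation from the open face next to the etheno bridge (the other face is screened by the aryl group and the C8 hydrogen) should set C3 with the benzyloxy group anti to the alkene.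

**Step 11**
Reactants: 27 methyl (1S,3S,4S,7S,8R)-3-(benzyloxy)-7-[3,4-bis(benzyloxy)phenyl]-5-[(1E)-3-({(2S)-3-[3,4-bis(benzyloxy)phenyl]-1-methoxy-1-oxopropan-2-yl}oxy)-3-oxoprop-1-en-1-yl]-2-oxobicyclo[2.2.2]oct-5-ene-8-carboxylate
Product: 28 methyl (1S,3S,4S,7S,8R)-7-(3,4-dihydroxyphenyl)-5-[(1E)-3-{[(2S)-3-(3,4-dihydroxyphenyl)-1-methoxy-1-oxopropan-2-yl]oxy}-3-oxoprop-1-en-1-yl]-3-hydroxy-2-oxobicyclo[2.2.2]oct-5-ene-8-carboxylate
Conditions: BCl3 (10 equiv), pentamethylbenzene (15 equiv), CH2Cl2, −78 to −40 °C; MeOH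
Reagents that add atoms: none
Why: Lewis-acid debenzylation in the presence of a non-nucleophilic cation scavenger should cleave the four aryl benzyl ethers and the one alkyl benzyl ether at low temperature without touching the esters, the alkenes or the ketone and without bringing any stereocentre into play.

**Compound list**
1 | 3,4-bis(benzyloxy)benzaldehyde | O=Cc1ccc(OCc2ccccc2)c(OCc2ccccc2)c1 | starting material
2 | (triphenylphosphoranylidene)acetaldehyde | O=CC=P(c1ccccc1)(c1ccccc1)c1ccccc1 | starting material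
3 | (2E)-3-[3,4-bis(benzyloxy)phenyl]prop-2-enal | O=C/C=C/c1ccc(OCc2ccccc2)c(OCc2ccccc2)c1 | intermediate
4 | sodium (1E)-3-methoxy-3-oxoprop-1-en-1-olate | [Na+].[O-]/C=C/C(=O)OC | starting material
5 | methyl (4R)-4-[3,4-bis(benzyloxy)phenyl]-2-oxo-3,4-dihydro-2H-pyran-5-carboxylate | O=C1C[C@H](c2ccc(OCc3ccccc3)c(OCc3ccccc3)c2)C(C(=O)OC)=CO1 | intermediate
6 | (1,3-dioxolan-2-ylmethyl)magnesium bromide | Br[Mg]CC1OCCO1 | starting material
7 | (3R,4E)-3-[3,4-bis(benzyloxy)phenyl]-6-(1,3-dioxolan-2-yl)-4-(methoxycarbonyl)hex-4-enoic acid | OC(=O)C[C@H](c1ccc(OCc2ccccc2)c(OCc2ccccc2)c1)/C(C(=O)OC)=C\CC1OCCO1 | intermediate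
8 | (benzyloxy)acetyl chloride | O=C(Cl)COCc1ccccc1 | starting material
9 | prop-2-en-1-ol | OCC=C | starting material
10 | prop-2-en-1-yl (benzyloxy)acetate | C=CCOC(=O)COCc1ccccc1 | intermediate
11 | methyl (2E,3R)-3-[3,4-bis(benzyloxy)phenyl]-2-[2-(1,3-dioxolan-2-yl)ethylidene]-5-(1H-imidazol-1-yl)-5-oxopentanoate (acyl imidazolide of 7, formed in the flask) | O=C(C[C@H](c1ccc(OCc2ccccc2)c(OCc2ccccc2)c1)/C(C(=O)OC)=C\CC1OCCO1)n1ccnc1 | intermediate
12 | lithium 2-(benzyloxy)-1-(prop-2-en-1-yloxy)ethen-1-olate (lithium enolate of 10, formed in the flask) | C=CCOC(O[Li])=COCc1ccccc1 | intermediate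
13 | prop-2-en-1-yl (5R,6E)-2-(benzyloxy)-5-[3,4-bis(benzyloxy)phenyl]-8-(1,3-dioxolan-2-yl)-6-(methoxycarbonyl)-3-oxooct-6-enoate (C2 epimers) | C=CCOC(=O)C(OCc1ccccc1)C(=O)C[C@H](c1ccc(OCc2ccccc2)c(OCc2ccccc2)c1)/C(C(=O)OC)=C\CC1OCCO1 | intermediate
14 | prop-2-en-1-yl (6E)-2-(benzyloxy)-5-[3,4-bis(benzyloxy)phenyl]-4-[(E)-(dimethylamino)methylidene]-8-(1,3-dioxolan-2-yl)-6-(methoxycarbonyl)-3-oxooct-6-enoate (aryl-bearing carbon as in 13; formed in the flask) | C=CCOC(=O)C(OCc1ccccc1)C(=O)/C(=C/N(C)C)[C@H](c1ccc(OCc2ccccc2)c(OCc2ccccc2)c1)/C(C(=O)OC)=C\CC1OCCO1 | intermediate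
15 | prop-2-en-1-yl (5R,6E)-2-(benzyloxy)-5-[3,4-bis(benzyloxy)phenyl]-4,8-bis(1,3-dioxolan-2-yl)-6-(methoxycarbonyl)-3-oxooct-6-enoate (C2 and C4 epimers) | C=CCOC(=O)C(OCc1ccccc1)C(=O)C(C1OCCO1)[C@H](c1ccc(OCc2ccccc2)c(OCc2ccccc2)c1)/C(C(=O)OC)=C\CC1OCCO1 | intermediate
16 | 1-(prop-2-en-1-yl) 3-methyl (2R,3R,4S)-1-(benzyloxy)-4-[3,4-bis(benzyloxy)phenyl]-5-(1,3-dioxolan-2-yl)-2-(1,3-dioxolan-2-ylmethyl)-6-oxocyclohexane-1,3-dicarboxylate (C1 and C5 epimers; formed in the flask) | O=C1C(C2OCCO2)[C@H](c2ccc(OCc3ccccc3)c(OCc3ccccc3)c2)[C@@H](C(=O)OC)[C@@H](CC2OCCO2)C1(OCc1ccccc1)C(=O)OCC=C | intermediate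
17 | 1-(prop-2-en-1-yl) 3-methyl (2R,3R,4S)-1-(benzyloxy)-4-[3,4-bis(benzyloxy)phenyl]-5-formyl-6-oxo-2-(2-oxoethyl)cyclohexane-1,3-dicarboxylate (C1 and C5 epimers; formed in the flask) | O=C1C(C=O)[C@H](c2ccc(OCc3ccccc3)c(OCc3ccccc3)c2)[C@@H](C(=O)OC)[C@@H](CC=O)C1(OCc1ccccc1)C(=O)OCC=C | intermediate
18 | 3-(prop-2-en-1-yl) 8-methyl (1S,4S,7S,8R)-3-(benzyloxy)-7-[3,4-bis(benzyloxy)phenyl]-5-formyl-2-oxobicyclo[2.2.2]oct-5-ene-3,8-dicarboxylate (C3 epimers) | COC(=O)[C@H]1[C@H]2C(C=O)=C[C@H](C(=O)C2(OCc3ccccc3)C(=O)OCC=C)[C@@H]1c1ccc(OCc2ccccc2)c(OCc2ccccc2)c1 | intermediate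
19 | 1,2-bis(benzyloxy)-4-bromobenzene | Brc1ccc(OCc2ccccc2)c(OCc2ccccc2)c1 | starting material
20 | methyl (2S)-oxirane-2-carboxylate | COC(=O)[C@@H]1CO1 | starting material
21 | [3,4-bis(benzyloxy)phenyl]magnesium bromide (formed in the flask) | Br[Mg]c1ccc(OCc2ccccc2)c(OCc2ccccc2)c1 | intermediate
22 | methyl (2S)-3-[3,4-bis(benzyloxy)phenyl]-2-hydroxypropanoate | COC(=O)[C@@H](O)Cc1ccc(OCc2ccccc2)c(OCc2ccccc2)c1 | intermediate
23 | (triphenylphosphoranylidene)ketene | O=C=C=P(c1ccccc1)(c1ccccc1)c1ccccc1 | starting material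
24 | methyl (2S)-3-[3,4-bis(benzyloxy)phenyl]-2-{[(triphenylphosphoranylidene)acetyl]oxy}propanoate (formed in the flask) | COC(=O)[C@@H](OC(=O)C=P(c1ccccc1)(c1ccccc1)c1ccccc1)Cc1ccc(OCc2ccccc2)c(OCc2ccccc2)c1 | intermediate
25 | 3-(prop-2-en-1-yl) 8-methyl (1S,4S,7S,8R)-3-(benzyloxy)-7-[3,4-bis(benzyloxy)phenyl]-5-[(1E)-3-({(2S)-3-[3,4-bis(benzyloxy)phenyl]-1-methoxy-1-oxopropan-2-yl}oxy)-3-oxoprop-1-en-1-yl]-2-oxobicyclo[2.2.2]oct-5-ene-3,8-dicarboxylate (C3 epimers) | COC(=O)[C@H]1[C@H]2C(/C=C/C(=O)O[C@@H](Cc3ccc(OCc4ccccc4)c(OCc4ccccc4)c3)C(=O)OC)=C[C@H](C(=O)C2(OCc3ccccc3)C(=O)OCC=C)[C@@H]1c1ccc(OCc2ccccc2)c(OCc2ccccc2)c1 | intermediate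
26 | (1S,4S,7S,8R)-3-(benzyloxy)-7-[3,4-bis(benzyloxy)phenyl]-5-[(1E)-3-({(2S)-3-[3,4-bis(benzyloxy)phenyl]-1-methoxy-1-oxopropan-2-yl}oxy)-3-oxoprop-1-en-1-yl]-8-(methoxycarbonyl)-2-oxobicyclo[2.2.2]oct-5-ene-3-carboxylic acid (C3 epimers; formed in the flask) | COC(=O)[C@H]1[C@H]2C(/C=C/C(=O)O[C@@H](Cc3ccc(OCc4ccccc4)c(OCc4ccccc4)c3)C(=O)OC)=C[C@H](C(=O)C2(OCc3ccccc3)C(=O)O)[C@@H]1c1ccc(OCc2ccccc2)c(OCc2ccccc2)c1 | intermediate
27 | methyl (1S,3S,4S,7S,8R)-3-(benzyloxy)-7-[3,4-bis(benzyloxy)phenyl]-5-[(1E)-3-({(2S)-3-[3,4-bis(benzyloxy)phenyl]-1-methoxy-1-oxopropan-2-yl}oxy)-3-oxoprop-1-en-1-yl]-2-oxobicyclo[2.2.2]oct-5-ene-8-carboxylate | COC(=O)[C@H]1[C@H]2C(/C=C/C(=O)O[C@@H](Cc3ccc(OCc4ccccc4)c(OCc4ccccc4)c3)C(=O)OC)=C[C@H](C(=O)[C@H]2OCc3ccccc3)[C@@H]1c1ccc(OCc2ccccc2)c(OCc2ccccc2)c1 | intermediate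
28 | methyl (1S,3S,4S,7S,8R)-7-(3,4-dihydroxyphenyl)-5-[(1E)-3-{[(2S)-3-(3,4-dihydroxyphenyl)-1-methoxy-1-oxopropan-2-yl]oxy}-3-oxoprop-1-en-1-yl]-3-hydroxy-2-oxobicyclo[2.2.2]oct-5-ene-8-carboxylate (ester syn, aryl and hydroxyl anti to the C5=C6 bridge) | COC(=O)[C@H]1[C@H]2C(/C=C/C(=O)O[C@@H](Cc3ccc(O)c(O)c3)C(=O)OC)=C[C@H](C(=O)[C@H]2O)[C@@H]1c1ccc(O)c(O)c1 | target

**Step count and risks**
Total steps: 11. Longest linear sequence: 9 (steps 1, 2, 3, 5, 6, 7, 9, 10, 11).

Step 7. What may go wrong: the 6-endo Michael addition onto the trisubstituted, branched acrylate may be slow, so that β-elimination of the acetal next to the ketone or, once acid is added, aldol addition at the doubly activated carbon competes and the order of the two ring closures is lost. The fallback changes the approach to ring closure before formylation. It sets out from 13: catalytic Cs2CO3 in MeCN should close the cyclohexanone on the simpler β-keto ester, where only the alkylidene exerts allylic strain, to give 1-(prop-2-en-1-yl) 3-methyl (2R,3R,4S)-1-(benzyloxy)-4-[3,4-bis(benzyloxy)phenyl]-2-(1,3-dioxolan-2-ylmethyl)-6-oxocyclohexane-1,3-dicarboxylate F1. Me2NCH(OMe)2 then aminomethylenates the one remaining α-methylene to give the 5-[(E)-(dimethylamino)methylidene] derivative of that cyclohexanone F2. AcOH–H2O with pyrrolidine at 60 °C frees the aldehyde and condenses its α-carbon with the vinylogous formamide carbon (Mannich-type addition, then loss of dimethylamine), and the route is rejoined at 18.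

Step 3. What may go wrong: 1,2-addition of the organomagnesium reagent to the lactone carbonyl may outrun the copper-mediated addition–elimination, or the alkene geometry may be scrambled. The fallback replaces conjugate substitution by cross-coupling. It sets out from 5: N,O-dimethylhydroxylamine in toluene should open the enol lactone at the acyl carbon to methyl (3R)-3-[3,4-bis(benzyloxy)phenyl]-2-(hydroxymethylidene)-5-[methoxy(methyl)amino]-5-oxopentanoate F3. TsCl, N-methylimidazole and Et3N should give the (E)-enol tosylate, methyl (2E,3R)-3-[3,4-bis(benzyloxy)phenyl]-5-[methoxy(methyl)amino]-2-{[(4-methylbenzenesulfonyl)oxy]methylidene}-5-oxopentanoate F4. Negishi coupling with (1,3-dioxolan-2-ylmethyl)zinc bromide (Pd(OAc)2, 2-dicyclohexylphosphino-2',6'-dimethoxybiphenyl, THF) should give with retention methyl (2E,3R)-3-[3,4-bis(benzyloxy)phenyl]-2-[2-(1,3-dioxolan-2-yl)ethylidene]-5-[methoxy(methyl)amino]-5-oxopentanoate F5. Acylation of lithium enolate 12 by this N-methoxy-N-methylamide rejoins the route at 13.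

Step 10. What may go wrong: ketonisation of the enol by protonation from the face screened by the aryl group (poor or reversed facial selectivity at C3), or partial conjugate reduction of the dienoate by palladium hydride. The fallback delivers oxygen instead of hydrogen, which inverts the outcome of the same facial preference. It sets out from 27 as obtained, whatever its configuration at C3: SmI2 in THF–MeOH at −78 °C should remove the α-benzyloxy group to give methyl (1S,4S,7S,8S)-7-[3,4-bis(benzyloxy)phenyl]-5-[(1E)-3-({(2S)-3-[3,4-bis(benzyloxy)phenyl]-1-methoxy-1-oxopropan-2-yl}oxy)-3-oxoprop-1-en-1-yl]-2-oxobicyclo[2.2.2]oct-5-ene-8-carboxylate F6. Me3SiOTf and Et3N should give the only possible silyl enol ether, the 2-(trimethylsilyloxy)bicyclo[2.2.2]octa-2,5-diene F7. Rubottom oxidation (m-CPBA, then mild aqueous acid) should deliver oxygen to the face the proton preferred and give the tetra-O-benzyl α-hydroxy ketone F8. BCl3 and pentamethylbenzene, as in step 11, then give 28.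

**Further compounds**
F1 | step 7 | 1-(prop-2-en-1-yl) 3-methyl (2R,3R,4S)-1-(benzyloxy)-4-[3,4-bis(benzyloxy)phenyl]-2-(1,3-dioxolan-2-ylmethyl)-6-oxocyclohexane-1,3-dicarboxylate (C1 epimers) | O=C1C[C@H](c2ccc(OCc3ccccc3)c(OCc3ccccc3)c2)[C@@H](C(=O)OC)[C@@H](CC2OCCO2)C1(OCc1ccccc1)C(=O)OCC=C
F2 | step 7 | 1-(prop-2-en-1-yl) 3-methyl 1-(benzyloxy)-4-[3,4-bis(benzyloxy)phenyl]-5-[(E)-(dimethylamino)methylidene]-2-(1,3-dioxolan-2-ylmethyl)-6-oxocyclohexane-1,3-dicarboxylate (ring configuration as in F1) | O=C1/C(=C/N(C)C)[C@H](c2ccc(OCc3ccccc3)c(OCc3ccccc3)c2)[C@@H](C(=O)OC)[C@@H](CC2OCCO2)C1(OCc1ccccc1)C(=O)OCC=C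
F3 | step 3 | methyl (3R)-3-[3,4-bis(benzyloxy)phenyl]-2-(hydroxymethylidene)-5-[methoxy(methyl)amino]-5-oxopentanoate | CON(C)C(=O)C[C@H](c1ccc(OCc2ccccc2)c(OCc2ccccc2)c1)C(C(=O)OC)=CO
F4 | step 3 | methyl (2E,3R)-3-[3,4-bis(benzyloxy)phenyl]-5-[methoxy(methyl)amino]-2-{[(4-methylbenzenesulfonyl)oxy]methylidene}-5-oxopentanoate | CON(C)C(=O)C[C@H](c1ccc(OCc2ccccc2)c(OCc2ccccc2)c1)/C(C(=O)OC)=C\OS(=O)(=O)c1ccc(C)cc1
F5 | step 3 | methyl (2E,3R)-3-[3,4-bis(benzyloxy)phenyl]-2-[2-(1,3-dioxolan-2-yl)ethylidene]-5-[methoxy(methyl)amino]-5-oxopentanoate | CON(C)C(=O)C[C@H](c1ccc(OCc2ccccc2)c(OCc2ccccc2)c1)/C(C(=O)OC)=C\CC1OCCO1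
F6 | step 10 | methyl (1S,4S,7S,8S)-7-[3,4-bis(benzyloxy)phenyl]-5-[(1E)-3-({(2S)-3-[3,4-bis(benzyloxy)phenyl]-1-methoxy-1-oxopropan-2-yl}oxy)-3-oxoprop-1-en-1-yl]-2-oxobicyclo[2.2.2]oct-5-ene-8-carboxylate | COC(=O)[C@H]1[C@H]2C(/C=C/C(=O)O[C@@H](Cc3ccc(OCc4ccccc4)c(OCc4ccccc4)c3)C(=O)OC)=C[C@H](C(=O)C2)[C@@H]1c1ccc(OCc2ccccc2)c(OCc2ccccc2)c1
F7 | step 10 | methyl 7-[3,4-bis(benzyloxy)phenyl]-5-[(1E)-3-({(2S)-3-[3,4-bis(benzyloxy)phenyl]-1-methoxy-1-oxopropan-2-yl}oxy)-3-oxoprop-1-en-1-yl]-2-[(trimethylsilyl)oxy]bicyclo[2.2.2]octa-2,5-diene-8-carboxylate (configuration as in F6) | COC(=O)[C@H]1[C@H]2C(/C=C/C(=O)O[C@@H](Cc3ccc(OCc4ccccc4)c(OCc4ccccc4)c3)C(=O)OC)=C[C@H](C(O[Si](C)(C)C)=C2)[C@@H]1c1ccc(OCc2ccccc2)c(OCc2ccccc2)c1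
F8 | step 10 | methyl (1S,3S,4S,7S,8R)-7-[3,4-bis(benzyloxy)phenyl]-5-[(1E)-3-({(2S)-3-[3,4-bis(benzyloxy)phenyl]-1-methoxy-1-oxopropan-2-yl}oxy)-3-oxoprop-1-en-1-yl]-3-hydroxy-2-oxobicyclo[2.2.2]oct-5-ene-8-carboxylate | COC(=O)[C@H]1[C@H]2C(/C=C/C(=O)O[C@@H](Cc3ccc(OCc4ccccc4)c(OCc4ccccc4)c3)C(=O)OC)=C[C@H](C(=O)[C@H]2O)[C@@H]1c1ccc(OCc2ccccc2)c(OCc2ccccc2)c1
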